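**Retrosynthetic overview**

1. Ring A (the 3-hydroxybenzoyl group) is attached last at C8: lithiation of the only aromatic C–H of ring B, between O1 and O7, then acylation with a Weinreb amide.
2. The (3R)-carbinol comes from CBS reduction of the chroman-3-one. The ketone comes from a 2-methyl-4H-chromene by epoxidation and methyl transfer from AlMe3, which supplies the C3 oxygen and the second C2 methyl.
3. Key disconnection C2=C3: the pyran ring is closed by titanium-alkylidene carbonyl–olefin metathesis between the O-acetyl group on C8a and the C-allyl group on C4a.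
4. Enabling feature: O1 and C4 sit on adjacent carbons of ring B (C8a and C4a), so the acetate carbonyl carbon (future C2, already carrying one methyl) and the internal allyl carbon (future C3) close a six-membered ring. The allyl group, placed by an ortho-Claisen rearrangement, is the only monosubstituted olefin in the molecule.
5. The side-chain stereocentre is set by deconjugative Evans alkylation of a senecioyl imide with the ring B benzylic bromide, followed by methallyl chain extension. Ring order: ring B (from 2,4,6-trihydroxybenzaldehyde), pyran ring, ring A.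

Key step: step 15

Remark: chroman numbering (O1, C2, C3, C4, C4a, C5 to C8, C8a) is used for the target; the SMILES is read as (3R) in the pyran ring and (2R) in the side chain.

**Route**

Step 1
Reactants: 1 2,4,6-trihydroxybenzaldehyde
Product: 2 4-formyl-3,5-dihydroxyphenyl 4-methylbenzenesulfonate
Conditions: TsCl (1.0 equiv), K2CO3, acetone, 0 °C to rt
Reagents that add atoms: p-toluenesulfonyl chloride, Cc1ccc(S(=O)(=O)Cl)cc1
Why: The 4-OH is the most acidic hydroxyl and the only one not hydrogen-bonded to the formyl group, so selective O-sulfonylation should occur there; the sulfonate also makes the later benzylic bromide less prone to ionize.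

Step 2
Reactants: 2 4-formyl-3,5-dihydroxyphenyl 4-methylbenzenesulfonate
Product: 3 4-formyl-3-hydroxy-5-(methoxymethoxy)phenyl 4-methylbenzenesulfonate
Conditions: MOMCl (1.1 equiv), i-Pr2NEt, CH2Cl2, 0 °C
Reagents that add atoms: chloromethyl methyl ether, COCCl
Why: The two chelated hydroxyls are equivalent, and after the first O-alkylation the remaining one stays hydrogen-bonded to the aldehyde, so mono-protection (Williamson-type etherification) should stop cleanly.

Step 3
Reactants: 3 4-formyl-3-hydroxy-5-(methoxymethoxy)phenyl 4-methylbenzenesulfonate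
Product: 4 3-(allyloxy)-4-formyl-5-(methoxymethoxy)phenyl 4-methylbenzenesulfonate
Conditions: allyl bromide, K2CO3, DMF, rt
Reagents that add atoms: allyl bromide, C=CCBr
Why: Williamson allylation of the last free phenol with a reactive allylic halide under carbonate conditions that leave the aryl sulfonate and the acetal intact.

Step 4
Reactants: 4 3-(allyloxy)-4-formyl-5-(methoxymethoxy)phenyl 4-methylbenzenesulfonate
Product: 5 2-allyl-4-formyl-3-hydroxy-5-(methoxymethoxy)phenyl 4-methylbenzenesulfonate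
Conditions: N,N-diethylaniline, 190 °C
Reagents that add atoms: none
Why: Aromatic Claisen rearrangement; one ortho carbon of the allyloxy group carries the formyl group, so the [3,3] shift can only deliver the allyl group to the carbon between the new phenol and the sulfonate (future C4a).

Step 5
Reactants: 5 2-allyl-4-formyl-3-hydroxy-5-(methoxymethoxy)phenyl 4-methylbenzenesulfonate
Product: 6 2-allyl-4-formyl-3-methoxy-5-(methoxymethoxy)phenyl 4-methylbenzenesulfonate
Conditions: MeI, K2CO3, DMF, 40 °C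
Reagents that add atoms: iodomethane, CI
Why: O-methylation (Williamson) of the chelated phenol installs the C5 methoxy group of the target.

Step 6
Reactants: 6 2-allyl-4-formyl-3-methoxy-5-(methoxymethoxy)phenyl 4-methylbenzenesulfonate
Product: 7 2-allyl-4-(hydroxymethyl)-3-methoxy-5-(methoxymethoxy)phenyl 4-methylbenzenesulfonate
Conditions: NaBH4, MeOH/THF, 0 °C
Reagents that add atoms: none
Why: Borohydride reduction of the aldehyde; sulfonate, acetal and olefin are inert.

Step 7
Reactants: 7 2-allyl-4-(hydroxymethyl)-3-methoxy-5-(methoxymethoxy)phenyl 4-methylbenzenesulfonate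
Product: 8 2-allyl-4-(bromomethyl)-3-methoxy-5-(methoxymethoxy)phenyl 4-methylbenzenesulfonate
Conditions: CBr4, PPh3, CH2Cl2, 0 °C; used at once
Reagents that add atoms: carbon tetrabromide, BrC(Br)(Br)Br
Why: Appel bromination under neutral conditions; the para sulfonate lowers the tendency of this 2,6-dioxygenated benzylic bromide to ionize and self-alkylate.

Step 8
Reactants: 9 (R)-4-benzyloxazolidin-2-one
Product: 11 (R)-4-benzyl-3-(3-methylbut-2-enoyl)oxazolidin-2-one, via lithium oxazolidinide 10 (not isolated)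
Conditions: n-BuLi, THF, −78 °C; then 3-methylbut-2-enoyl chloride, −78 to 0 °C
Reagents that add atoms: 3-methylbut-2-enoyl chloride, CC(C)=CC(=O)Cl
Why: Standard N-acylation of the lithiated Evans auxiliary with an acid chloride.

Step 9
Reactants: 11 (R)-4-benzyl-3-(3-methylbut-2-enoyl)oxazolidin-2-one, 8 2-allyl-4-(bromomethyl)-3-methoxy-5-(methoxymethoxy)phenyl 4-methylbenzenesulfonate
Product: 13 (4R)-4-benzyl-3-[(2R)-2-{[3-allyl-2-methoxy-6-(methoxymethoxy)-4-(tosyloxy)phenyl]methyl}-3-methylbut-3-enoyl]oxazolidin-2-one, via sodium dienolate 12 (not isolated)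
Conditions: NaN(SiMe3)2, THF, −78 °C; then 8, −78 to −40 °C
Reagents that add atoms: none
Why: Evans alkylation of the chelated (Z)-dienolate formed by γ-deprotonation: the benzylic bromide should react at Cα (deconjugative alkylation) on the face opposite the benzyl group of the (R)-auxiliary, which sets the (R) stereocentre and creates the isopropenyl group in the same step.

Step 10
Reactants: 13 (4R)-4-benzyl-3-[(2R)-2-{[3-allyl-2-methoxy-6-(methoxymethoxy)-4-(tosyloxy)phenyl]methyl}-3-methylbut-3-enoyl]oxazolidin-2-one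
Product: 14 2-allyl-4-[(2R)-2-(hydroxymethyl)-3-methylbut-3-en-1-yl]-3-methoxy-5-(methoxymethoxy)phenyl 4-methylbenzenesulfonate
Conditions: LiBH4, MeOH (1 equiv), Et2O, 0 °C
Reagents that add atoms: none
Why: Reductive removal of the auxiliary with the non-basic LiBH4 should give the primary alcohol without epimerization or double-bond migration; the aryl sulfonate is not reduced.

Step 11
Reactants: 14 2-allyl-4-[(2R)-2-(hydroxymethyl)-3-methylbut-3-en-1-yl]-3-methoxy-5-(methoxymethoxy)phenyl 4-methylbenzenesulfonate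
Product: 15 2-allyl-3-methoxy-5-(methoxymethoxy)-4-[(2R)-3-methyl-2-(tosyloxymethyl)but-3-en-1-yl]phenyl 4-methylbenzenesulfonate
Conditions: TsCl, Et3N, DMAP (cat.), CH2Cl2, 0 °C to rt
Reagents that add atoms: p-toluenesulfonyl chloride, Cc1ccc(S(=O)(=O)Cl)cc1
Why: Sulfonylation of the primary alcohol gives a leaving group for SN2 coupling without touching the stereocentre.

Step 12
Reactants: 15 2-allyl-3-methoxy-5-(methoxymethoxy)-4-[(2R)-3-methyl-2-(tosyloxymethyl)but-3-en-1-yl]phenyl 4-methylbenzenesulfonate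
Product: 16 2-allyl-3-methoxy-5-(methoxymethoxy)-4-[(2R)-5-methyl-2-(prop-1-en-2-yl)hex-5-en-1-yl]phenyl 4-methylbenzenesulfonate
Conditions: 2-methylallylmagnesium chloride, Li2CuCl4 (5 mol%), THF, −30 to 0 °C
Reagents that add atoms: 2-methylallylmagnesium chloride, CC(=C)C[Mg]Cl
Why: Copper-catalysed SN2 coupling of an allylic Grignard reagent with a primary alkyl tosylate; the methallyl nucleophile is symmetrical, the aryl sulfonate is inert without nickel or palladium, and the low temperature suppresses E2 elimination.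

Step 13
Reactants: 16 2-allyl-3-methoxy-5-(methoxymethoxy)-4-[(2R)-5-methyl-2-(prop-1-en-2-yl)hex-5-en-1-yl]phenyl 4-methylbenzenesulfonate
Product: 17 2-allyl-3-methoxy-5-(methoxymethoxy)-4-[(2R)-5-methyl-2-(prop-1-en-2-yl)hex-5-en-1-yl]phenol
Conditions: KOH, dioxane/H2O, 90 °C; then aq. NH4Cl
Reagents that add atoms: none
Why: Hydroxide attacks sulfur of the aryl sulfonate (S–O cleavage) and releases the phenol that becomes O1; acetal, ethers and olefins are stable to aqueous base, and the absence of an alcohol solvent avoids alkyl sulfonate formation.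

Step 14
Reactants: 17 2-allyl-3-methoxy-5-(methoxymethoxy)-4-[(2R)-5-methyl-2-(prop-1-en-2-yl)hex-5-en-1-yl]phenol
Product: 18 2-allyl-3-methoxy-5-(methoxymethoxy)-4-[(2R)-5-methyl-2-(prop-1-en-2-yl)hex-5-en-1-yl]phenyl acetate
Conditions: Ac2O, pyridine, DMAP (cat.), CH2Cl2, 0 °C to rt
Reagents that add atoms: acetic anhydride, CC(=O)OC(C)=O
Why: O-acetylation puts the future C2 with its first methyl group on O1, next to the allyl group.

Step 15
Reactants: 18 2-allyl-3-methoxy-5-(methoxymethoxy)-4-[(2R)-5-methyl-2-(prop-1-en-2-yl)hex-5-en-1-yl]phenyl acetate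
Product: 19 5-methoxy-7-(methoxymethoxy)-2-methyl-6-[(2R)-5-methyl-2-(prop-1-en-2-yl)hex-5-en-1-yl]-4H-chromene
Conditions: TiCl4, TMEDA, Zn, PbCl2 (cat.), CH3CHBr2, THF/CH2Cl2, 0 to 65 °C; aq. K2CO3 work-up, Et3N-deactivated silica
Reagents that add atoms: none
Why: Zn, TiCl4·TMEDA and CH3CHBr2 generate a titanium ethylidene that exchanges with the allyl group on C4a through a titanacyclobutane, releasing propene and leaving a titanium alkylidene on the future C3; this alkylidene adds across the acetate carbonyl on O1, and the oxatitanacyclobutane collapses to the C2=C3 enol ether and a titanium oxide. The closest known reaction type is the titanium-mediated cyclization of olefinic esters to six- and seven-membered cyclic enol ethers (Takai–Utimoto or Tebbe reagents). The pyran ring closes as a six-membered ring by intramolecular carbonyl olefination, with the new double bond endocyclic and the tether fixed by the ortho relationship of O1 and C4 on ring B. No stereocentre is created; C3 is left trigonal so that its configuration can be set later by reagent control. The step needs chemoselectivity for the allyl group over the two 1,1-disubstituted olefins of the side chain, which do not undergo alkylidene exchange, and it needs exchange to precede direct ethylidenation of the carbonyl, which the unhindered terminal olefin and the six-membered closure should favour.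

Step 16
Reactants: 19 5-methoxy-7-(methoxymethoxy)-2-methyl-6-[(2R)-5-methyl-2-(prop-1-en-2-yl)hex-5-en-1-yl]-4H-chromene
Product: 21 5-methoxy-7-(methoxymethoxy)-2,2-dimethyl-6-[(2R)-5-methyl-2-(prop-1-en-2-yl)hex-5-en-1-yl]chroman-3-ol as both C3 epimers, via 2,3-epoxychroman 20 (not isolated)
Conditions: DMDO (1.05 equiv, acetone), CH2Cl2, −78 to 0 °C; evaporate; AlMe3, CH2Cl2, −78 to −30 °C; Rochelle salt work-up
Reagents that add atoms: dimethyldioxirane, CC1(C)OO1; trimethylaluminium, C[Al](C)C
Why: The electron-rich enol ether should be epoxidized much faster than the 1,1-disubstituted olefins, and AlMe3 should open the epoxy ketal at C2 through the ring oxocarbenium ion and transfer methyl there (as in C-glycoside synthesis from glycal epoxides), making C2 a non-stereogenic gem-dimethyl carbon and placing oxygen on C3 without facial control, which the next two steps correct.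

Step 17
Reactants: 21 5-methoxy-7-(methoxymethoxy)-2,2-dimethyl-6-[(2R)-5-methyl-2-(prop-1-en-2-yl)hex-5-en-1-yl]chroman-3-ol as both C3 epimers
Product: 22 5-methoxy-7-(methoxymethoxy)-2,2-dimethyl-6-[(2R)-5-methyl-2-(prop-1-en-2-yl)hex-5-en-1-yl]chroman-3-one
Conditions: Dess–Martin periodinane, NaHCO3, CH2Cl2, 0 °C to rt
Reagents that add atoms: none
Why: Buffered Dess–Martin oxidation converts both epimers into one ketone whose two flanks (quaternary C2 and benzylic CH2) differ strongly in size.

Step 18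
Reactants: 22 5-methoxy-7-(methoxymethoxy)-2,2-dimethyl-6-[(2R)-5-methyl-2-(prop-1-en-2-yl)hex-5-en-1-yl]chroman-3-one
Product: 23 (3R)-5-methoxy-7-(methoxymethoxy)-2,2-dimethyl-6-[(2R)-5-methyl-2-(prop-1-en-2-yl)hex-5-en-1-yl]chroman-3-ol
Conditions: (S)-Me-CBS oxazaborolidine [(S)-1-methyl-3,3-diphenyltetrahydro-1H,3H-pyrrolo[1,2-c][1,3,2]oxazaborole] (20 mol%), catecholborane, toluene, −78 to −40 °C
Reagents that add atoms: none
Why: Corey–Bakshi–Shibata reduction: with the quaternary C2 as the large group and the C4 methylene as the small group, the (S)-catalyst should deliver hydride to the Si face of C3 and give the (3R)-carbinol, as for tert-alkyl ketones; catecholborane does not hydroborate the olefins at this temperature.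

Step 19
Reactants: 24 methyl 3-hydroxybenzoate
Product: 25 methyl 3-(methoxymethoxy)benzoate
Conditions: MOMCl, i-Pr2NEt, CH2Cl2, 0 °C to rt
Reagents that add atoms: chloromethyl methyl ether, COCCl
Why: Routine protection of the ring A phenol as an acetal stable to organolithium reagents.

Step 20
Reactants: 25 methyl 3-(methoxymethoxy)benzoate
Product: 26 N-methoxy-3-(methoxymethoxy)-N-methylbenzamide
Conditions: MeNH(OMe)·HCl, i-PrMgCl, THF, −20 °C
Reagents that add atoms: N,O-dimethylhydroxylamine hydrochloride, CNOC.Cl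
Why: Direct conversion of the ester into the Weinreb amide by the magnesium amide formed in the flask.

Step 21
Reactants: 23 (3R)-5-methoxy-7-(methoxymethoxy)-2,2-dimethyl-6-[(2R)-5-methyl-2-(prop-1-en-2-yl)hex-5-en-1-yl]chroman-3-ol, 26 N-methoxy-3-(methoxymethoxy)-N-methylbenzamide
Product: 28 [(3R)-3-hydroxy-5-methoxy-7-(methoxymethoxy)-2,2-dimethyl-6-[(2R)-5-methyl-2-(prop-1-en-2-yl)hex-5-en-1-yl]chroman-8-yl][3-(methoxymethoxy)phenyl]methanone, via dilithio species 27 (not isolated)
Conditions: n-BuLi (2.3 equiv), THF, −20 to 0 °C; then 26, −78 to 0 °C; aq. NH4Cl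
Reagents that add atoms: none
Why: Directed ortho-metalation: after O-deprotonation, the only aromatic C–H (C8), flanked by O1 and the MOM ether, should be lithiated, and the aryllithium is acylated once by the Weinreb amide because the chelated tetrahedral adduct survives until work-up.

Step 22
Reactants: 28 [(3R)-3-hydroxy-5-methoxy-7-(methoxymethoxy)-2,2-dimethyl-6-[(2R)-5-methyl-2-(prop-1-en-2-yl)hex-5-en-1-yl]chroman-8-yl][3-(methoxymethoxy)phenyl]methanone
Product: 29 [(3R)-3,7-dihydroxy-5-methoxy-2,2-dimethyl-6-[(2R)-5-methyl-2-(prop-1-en-2-yl)hex-5-en-1-yl]chroman-8-yl](3-hydroxyphenyl)methanone (CNP0307300.2)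
Conditions: 2 M HCl (aq), MeOH/THF, 40 °C, stopped at full conversion
Reagents that add atoms: none
Why: Acid-catalysed acetal cleavage removes both MOM groups (the one ortho to the ketone fastest); dilute acid and moderate temperature are chosen so that the 1,1-disubstituted olefins are not protonated and do not cyclize onto the freed C7 phenol.

**Compound list**

1 | 2,4,6-trihydroxybenzaldehyde | O=Cc1c(O)cc(O)cc1O | starting material
2 | 4-formyl-3,5-dihydroxyphenyl 4-methylbenzenesulfonate | O=Cc1c(O)cc(OS(=O)(=O)c2ccc(C)cc2)cc1O | intermediate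
3 | 4-formyl-3-hydroxy-5-(methoxymethoxy)phenyl 4-methylbenzenesulfonate | O=Cc1c(O)cc(OS(=O)(=O)c2ccc(C)cc2)cc1OCOC | intermediate
4 | 3-(allyloxy)-4-formyl-5-(methoxymethoxy)phenyl 4-methylbenzenesulfonate | O=Cc1c(OCC=C)cc(OS(=O)(=O)c2ccc(C)cc2)cc1OCOC | intermediate
5 | 2-allyl-4-formyl-3-hydroxy-5-(methoxymethoxy)phenyl 4-methylbenzenesulfonate | O=Cc1c(O)c(CC=C)c(OS(=O)(=O)c2ccc(C)cc2)cc1OCOC | intermediate
6 | 2-allyl-4-formyl-3-methoxy-5-(methoxymethoxy)phenyl 4-methylbenzenesulfonate | O=Cc1c(OC)c(CC=C)c(OS(=O)(=O)c2ccc(C)cc2)cc1OCOC | intermediate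
7 | 2-allyl-4-(hydroxymethyl)-3-methoxy-5-(methoxymethoxy)phenyl 4-methylbenzenesulfonate | OCc1c(OC)c(CC=C)c(OS(=O)(=O)c2ccc(C)cc2)cc1OCOC | intermediate
8 | 2-allyl-4-(bromomethyl)-3-methoxy-5-(methoxymethoxy)phenyl 4-methylbenzenesulfonate | BrCc1c(OC)c(CC=C)c(OS(=O)(=O)c2ccc(C)cc2)cc1OCOC | intermediate
9 | (R)-4-benzyloxazolidin-2-one | O=C1OC[C@@H](Cc2ccccc2)N1 | starting material
10 | lithium (R)-4-benzyl-2-oxooxazolidin-3-ide | O=C1OC[C@@H](Cc2ccccc2)N1[Li] | intermediate (not isolated)
11 | (R)-4-benzyl-3-(3-methylbut-2-enoyl)oxazolidin-2-one | CC(C)=CC(=O)N1C(=O)OC[C@H]1Cc1ccccc1 | intermediate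
12 | sodium (Z)-dienolate of 11 | C=C(C)/C=C(\O[Na])N1C(=O)OC[C@H]1Cc1ccccc1 | intermediate (not isolated)
13 | (4R)-4-benzyl-3-[(2R)-2-{[3-allyl-2-methoxy-6-(methoxymethoxy)-4-(tosyloxy)phenyl]methyl}-3-methylbut-3-enoyl]oxazolidin-2-one | O=C(N1C(=O)OC[C@H]1Cc1ccccc1)[C@H](Cc1c(OC)c(CC=C)c(OS(=O)(=O)c2ccc(C)cc2)cc1OCOC)C(=C)C | intermediate
14 | 2-allyl-4-[(2R)-2-(hydroxymethyl)-3-methylbut-3-en-1-yl]-3-methoxy-5-(methoxymethoxy)phenyl 4-methylbenzenesulfonate | OC[C@H](Cc1c(OC)c(CC=C)c(OS(=O)(=O)c2ccc(C)cc2)cc1OCOC)C(=C)C | intermediate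
15 | 2-allyl-3-methoxy-5-(methoxymethoxy)-4-[(2R)-3-methyl-2-(tosyloxymethyl)but-3-en-1-yl]phenyl 4-methylbenzenesulfonate | Cc1ccc(S(=O)(=O)OC[C@H](Cc2c(OC)c(CC=C)c(OS(=O)(=O)c3ccc(C)cc3)cc2OCOC)C(=C)C)cc1 | intermediate
16 | 2-allyl-3-methoxy-5-(methoxymethoxy)-4-[(2R)-5-methyl-2-(prop-1-en-2-yl)hex-5-en-1-yl]phenyl 4-methylbenzenesulfonate | C=C(C)CC[C@H](Cc1c(OC)c(CC=C)c(OS(=O)(=O)c2ccc(C)cc2)cc1OCOC)C(=C)C | intermediate
17 | 2-allyl-3-methoxy-5-(methoxymethoxy)-4-[(2R)-5-methyl-2-(prop-1-en-2-yl)hex-5-en-1-yl]phenol | C=C(C)CC[C@H](Cc1c(OC)c(CC=C)c(O)cc1OCOC)C(=C)C | intermediate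
18 | 2-allyl-3-methoxy-5-(methoxymethoxy)-4-[(2R)-5-methyl-2-(prop-1-en-2-yl)hex-5-en-1-yl]phenyl acetate | C=C(C)CC[C@H](Cc1c(OC)c(CC=C)c(OC(C)=O)cc1OCOC)C(=C)C | intermediate
19 | 5-methoxy-7-(methoxymethoxy)-2-methyl-6-[(2R)-5-methyl-2-(prop-1-en-2-yl)hex-5-en-1-yl]-4H-chromene | C=C(C)CC[C@H](Cc1c(OC)c2c(cc1OCOC)OC(C)=CC2)C(=C)C | intermediate
20 | 2,3-epoxy-5-methoxy-7-(methoxymethoxy)-2-methyl-6-[(2R)-5-methyl-2-(prop-1-en-2-yl)hex-5-en-1-yl]chroman (both epoxide faces) | C=C(C)CC[C@H](Cc1c(OC)c2c(cc1OCOC)OC1(C)OC1C2)C(=C)C | intermediate (not isolated)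
21 | 5-methoxy-7-(methoxymethoxy)-2,2-dimethyl-6-[(2R)-5-methyl-2-(prop-1-en-2-yl)hex-5-en-1-yl]chroman-3-ol (both C3 epimers) | C=C(C)CC[C@H](Cc1c(OC)c2c(cc1OCOC)OC(C)(C)C(O)C2)C(=C)C | intermediate
22 | 5-methoxy-7-(methoxymethoxy)-2,2-dimethyl-6-[(2R)-5-methyl-2-(prop-1-en-2-yl)hex-5-en-1-yl]chroman-3-one | C=C(C)CC[C@H](Cc1c(OC)c2c(cc1OCOC)OC(C)(C)C(=O)C2)C(=C)C | intermediate
23 | (3R)-5-methoxy-7-(methoxymethoxy)-2,2-dimethyl-6-[(2R)-5-methyl-2-(prop-1-en-2-yl)hex-5-en-1-yl]chroman-3-ol | C=C(C)CC[C@H](Cc1c(OC)c2c(cc1OCOC)OC(C)(C)[C@H](O)C2)C(=C)C | intermediate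
24 | methyl 3-hydroxybenzoate | COC(=O)c1cccc(O)c1 | starting material
25 | methyl 3-(methoxymethoxy)benzoate | COCOc1cccc(C(=O)OC)c1 | intermediate
26 | N-methoxy-3-(methoxymethoxy)-N-methylbenzamide | CON(C)C(=O)c1cccc(OCOC)c1 | intermediate
27 | C8-lithio lithium alkoxide of 23 | C=C(C)CC[C@H](Cc1c(OC)c2c(c([Li])c1OCOC)OC(C)(C)[C@H](O[Li])C2)C(=C)C | intermediate (not isolated)
28 | [(3R)-3-hydroxy-5-methoxy-7-(methoxymethoxy)-2,2-dimethyl-6-[(2R)-5-methyl-2-(prop-1-en-2-yl)hex-5-en-1-yl]chroman-8-yl][3-(methoxymethoxy)phenyl]methanone | C=C(C)CC[C@H](Cc1c(OC)c2c(c(C(=O)c3cccc(OCOC)c3)c1OCOC)OC(C)(C)[C@H](O)C2)C(=C)C | intermediate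
29 | [(3R)-3,7-dihydroxy-5-methoxy-2,2-dimethyl-6-[(2R)-5-methyl-2-(prop-1-en-2-yl)hex-5-en-1-yl]chroman-8-yl](3-hydroxyphenyl)methanone | C=C(C)CC[C@H](Cc1c(O)c(C(=O)c2cccc(O)c2)c2c(c1OC)C[C@@H](O)C(C)(C)O2)C(=C)C | target

**Step count**

Total step count: 22 (19 on the main line, 1 for the imide 11, 2 for the Weinreb amide 26).
Longest linear sequence: 19 steps (steps 1 to 7, 9 to 18, 21 and 22).

**Steps most likely to fail**

Step 15. Direct ethylidenation of the acetate carbonyl may outrun alkylidene exchange at the allyl group, the allyl double bond may migrate into conjugation with ring B, and the enol ether may hydrolyse on work-up. The fallback splits the closure into two known operations. It sets out from 18: methylenation of the ester with Cp2TiMe2 (toluene, 70 °C) should give 2-allyl-3-methoxy-5-(methoxymethoxy)-4-[(2R)-5-methyl-2-(prop-1-en-2-yl)hex-5-en-1-yl]phenyl prop-1-en-2-yl ether F1. Ring-closing olefin metathesis of the allyl group with the enol ether, using the second-generation Grubbs catalyst RuCl2(=CHPh)(H2IMes)(PCy3) in toluene at 70 °C, should then form the same C2=C3 bond with loss of ethylene and come back to the route at 19.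

Step 16. The oxidant may also attack the side-chain olefins or ring B, and the labile epoxy ketal may collapse by hydride shift or ring opening before methyl transfer. The fallback gives up the carbon–carbon ring closure and sets C3 by reagent-controlled epoxidation; it sets out from 18 and comes back at 23, so that steps 15 to 18 are not needed. Cross-metathesis of the allyl group with 2-methylbut-2-ene (second-generation Grubbs catalyst RuCl2(=CHPh)(H2IMes)(PCy3), CH2Cl2, 40 °C) should give 3-methoxy-5-(methoxymethoxy)-2-(3-methylbut-2-en-1-yl)-4-[(2R)-5-methyl-2-(prop-1-en-2-yl)hex-5-en-1-yl]phenyl acetate F2. Shi epoxidation of the trisubstituted olefin (D-fructose-derived ketone, Oxone, K2CO3 buffer, MeCN/dimethoxymethane/H2O, 0 °C) should give 2-{[(2R)-3,3-dimethyloxiran-2-yl]methyl}-3-methoxy-5-(methoxymethoxy)-4-[(2R)-5-methyl-2-(prop-1-en-2-yl)hex-5-en-1-yl]phenyl acetate F3, the 1,1-disubstituted olefins being poor substrates for this catalyst. Neutral deacetylation (NH4OAc, aqueous MeOH) should free 2-{[(2R)-3,3-dimethyloxiran-2-yl]methyl}-3-methoxy-5-(methoxymethoxy)-4-[(2R)-5-methyl-2-(prop-1-en-2-yl)hex-5-en-1-yl]phenol F4. Camphorsulfonic acid (cat.) in CH2Cl2 at 0 °C should then open the epoxide at the tertiary carbon with the phenol oxygen (6-endo) and give 23 with C3 unchanged.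

Step 21. Lithiation may occur at benzylic or allylic positions instead of C8, or the alkoxide aggregate may metalate sluggishly. The fallback replaces C–H deprotonation by halogen–metal exchange; it sets out from 23 and comes back at 28. Electrophilic bromination of the very electron-rich ring at its only free position (NBS, 1.0 equiv, CH2Cl2, −78 °C) should give (3R)-8-bromo-5-methoxy-7-(methoxymethoxy)-2,2-dimethyl-6-[(2R)-5-methyl-2-(prop-1-en-2-yl)hex-5-en-1-yl]chroman-3-ol F5. Treatment with n-BuLi (2.2 equiv, THF, −78 °C; one equivalent for the hydroxyl, one for bromine–lithium exchange) and then with 26 should give 28.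

**Further compounds**

F1 | step 15 | 2-allyl-3-methoxy-5-(methoxymethoxy)-4-[(2R)-5-methyl-2-(prop-1-en-2-yl)hex-5-en-1-yl]phenyl prop-1-en-2-yl ether | C=C(C)CC[C@H](Cc1c(OC)c(CC=C)c(OC(C)=C)cc1OCOC)C(=C)C
F2 | step 16 | 3-methoxy-5-(methoxymethoxy)-2-(3-methylbut-2-en-1-yl)-4-[(2R)-5-methyl-2-(prop-1-en-2-yl)hex-5-en-1-yl]phenyl acetate | C=C(C)CC[C@H](Cc1c(OC)c(CC=C(C)C)c(OC(C)=O)cc1OCOC)C(=C)C
F3 | step 16 | 2-{[(2R)-3,3-dimethyloxiran-2-yl]methyl}-3-methoxy-5-(methoxymethoxy)-4-[(2R)-5-methyl-2-(prop-1-en-2-yl)hex-5-en-1-yl]phenyl acetate | C=C(C)CC[C@H](Cc1c(OC)c(C[C@H]2OC2(C)C)c(OC(C)=O)cc1OCOC)C(=C)C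
F4 | step 16 | 2-{[(2R)-3,3-dimethyloxiran-2-yl]methyl}-3-methoxy-5-(methoxymethoxy)-4-[(2R)-5-methyl-2-(prop-1-en-2-yl)hex-5-en-1-yl]phenol | C=C(C)CC[C@H](Cc1c(OC)c(C[C@H]2OC2(C)C)c(O)cc1OCOC)C(=C)C
F5 | step 21 | (3R)-8-bromo-5-methoxy-7-(methoxymethoxy)-2,2-dimethyl-6-[(2R)-5-methyl-2-(prop-1-en-2-yl)hex-5-en-1-yl]chroman-3-ol | C=C(C)CC[C@H](Cc1c(OC)c2c(c(Br)c1OCOC)OC(C)(C)[C@H](O)C2)C(=C)C
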